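**Retrosynthetic overview**

1. The last C–C bond is C6–C7, made by an sp2–sp2 Suzuki coupling instead of the usual C7=C8 aldol condensation: target ⇒ (Z)-exocyclic enol triflate 11 + (E)-alkenylboronate 14. The 7Z geometry comes from chelation-controlled triflation and 5E from syn-hydroboration; both are carried through with retention.
2. 11 ⇒ α′-formylation of bromo-enone 9, so C7 enters as a formyl carbon.
3. 9 ⇒ enone 7 by nucleophilic epoxidation, bromide opening and dehydration, which leaves the Z-olefin untouched.
4. 7 ⇒ (R)-4-silyloxycyclopentenone 3 + (Z)-oct-2-enylbarium; 1,2-addition anti to the OTBS group sets C12.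
5. Rings: the only ring (the cyclopentenone) is bought as a chiral-pool building block; no ring is formed in the route.

Assumption: compounds 1, 3, 12 and 13 are treated as commercially available.

**Route**

Step 1
Reactants: 1, (Z)-oct-2-en-1-ol
Product: 2, (Z)-1-chlorooct-2-ene
Conditions: NCS, Me2S, CH2Cl2, −20 → 0 °C
Reagents that add atoms: N-chlorosuccinimide, ClN1C(=O)CCC1=O
Why: Corey–Kim chlorination is an SN2 displacement at the primary allylic carbon, so there is no allylic transposition and the Z-olefin is kept.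

Step 2
Reactants: 2, (Z)-1-chlorooct-2-ene; 3, (R)-4-(tert-butyldimethylsilyloxy)cyclopent-2-en-1-one
Product: 4, (1S,4R)-4-(tert-butyldimethylsilyloxy)-1-[(Z)-oct-2-en-1-yl]cyclopent-2-en-1-ol (OH cis to OTBS)
Conditions: BaI2, Li biphenylide (2 equiv), THF, rt (gives reactive Ba); 2, −78 °C; then 3, −78 °C; aq NH4Cl; remove minor diastereomer by chromatography
Reagents that add atoms: none (both partners are the listed reactants)
Why: Yamamoto allylbarium addition: the (Z)-allylbarium is configurationally stable at −78 °C and adds 1,2 through its α-carbon (linear, Z retained); attack anti to the C4–OTBS group sets the carbinol centre that becomes C12 (R in the target).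

Step 3
Reactants: 4
Product: 5, (1S,4R)-1-[(Z)-oct-2-en-1-yl]cyclopent-2-ene-1,4-diol
Conditions: TBAF, THF, 0 °C
Reagents that add atoms: none
Why: Fluoride desilylation of the secondary TBS ether; no stereocentre is touched.

Step 4
Reactants: 5
Product: 6, (S)-4-hydroxy-4-[(Z)-oct-2-en-1-yl]cyclopent-2-en-1-one
Conditions: MnO2, CH2Cl2, rt
Reagents that add atoms: none
Why: MnO2 oxidises only the secondary allylic alcohol; the tertiary alcohol cannot be oxidised, and the neutral conditions avoid retro-aldol racemisation.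

Step 5
Reactants: 6
Product: 7, (S)-4-[(Z)-oct-2-en-1-yl]-4-(triethylsilyloxy)cyclopent-2-en-1-one
Conditions: TESOTf, 2,6-lutidine, CH2Cl2, −78 → 0 °C
Reagents that add atoms: triethylsilyl triflate, CC[Si](CC)(CC)OS(=O)(=O)C(F)(F)F
Why: Silylation of the hindered tertiary alcohol with a silyl triflate; the ether blocks retro-aldol and alkoxide chemistry in the basic steps that follow.

Step 6
Reactants: 7
Product: 8, (4S)-4-[(Z)-oct-2-en-1-yl]-4-(triethylsilyloxy)-6-oxabicyclo[3.1.0]hexan-2-one (2,3-epoxy ketone; epoxide diastereomers both converge in step 7)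
Conditions: 30% H2O2, NaOH (cat.), MeOH, 0 °C
Reagents that add atoms: hydrogen peroxide, OO
Why: Weitz–Scheffer nucleophilic epoxidation attacks only the electron-poor enone and leaves the isolated Z-olefin alone; the new epoxide stereocentres are erased in the next step.

Step 7
Reactants: 8
Product: 9, (S)-2-bromo-4-[(Z)-oct-2-en-1-yl]-4-(triethylsilyloxy)cyclopent-2-en-1-one
Conditions: LiBr, AcOH, THF, rt; then MsCl, Et3N, CH2Cl2, 0 °C
Reagents that add atoms: lithium bromide, [Li+].[Br-]
Why: Bromide opens the epoxy ketone by SN2 at the carbonyl-activated α-carbon (the β-carbon is neopentyl), and E1cB loss of the β-mesylate gives the α-bromoenone without any electrophilic bromine that would attack the Z-olefin.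

Step 8
Reactants: 9
Product: 10, (4R,5Z)-2-bromo-5-(hydroxymethylidene)-4-[(Z)-oct-2-en-1-yl]-4-(triethylsilyloxy)cyclopent-2-en-1-one (H-bonded enol of the α′-formyl ketone; the descriptor changes from S to R only because CIP priorities change)
Conditions: LiHMDS, THF, −78 °C; CF3CH2OCHO, −78 °C; pH 7 buffer
Reagents that add atoms: 2,2,2-trifluoroethyl formate, O=COCC(F)(F)F
Why: Crossed Claisen formylation of the kinetic α′-lithium enolate (the only enolisable position) with the activated formate, which reacts at −78 °C.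

Step 9
Reactants: 10
Product: 11, (Z)-[(5R)-3-bromo-5-[(Z)-oct-2-en-1-yl]-2-oxo-5-(triethylsilyloxy)cyclopent-3-en-1-ylidene]methyl trifluoromethanesulfonate (OTf cis to the ring C=O)
Conditions: LiHMDS, THF, −78 °C; Comins' reagent, −78 → −20 °C
Reagents that add atoms: Comins' reagent, N-(5-chloro-2-pyridyl)bis(trifluoromethanesulfonimide), O=S(=O)(N(c1ccc(Cl)cn1)S(=O)(=O)C(F)(F)F)C(F)(F)F
Why: O-triflation of the lithium-chelated U-shaped β-keto-aldehyde enolate (the same control as Z-selective enol triflation of β-keto esters) puts OTf syn to C=O, and A(1,3) strain with the quaternary carbon disfavours the E isomer.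

Step 10
Reactants: 12, methyl hex-5-ynoate; 13, pinacolborane
Product: 14, methyl (E)-6-(4,4,5,5-tetramethyl-1,3,2-dioxaborolan-2-yl)hex-5-enoate
Conditions: HBpin, Cy2BH (10 mol %), neat, rt
Reagents that add atoms: none (both partners are the listed reactants)
Why: Dialkylborane-catalysed syn, anti-Markovnikov hydroboration of the terminal alkyne gives only the (E)-alkenylboronate and tolerates the ester.

Step 11
Reactants: 11; 14
Product: 15, methyl (5E,7Z,12R,14Z)-10-bromo-9-oxo-12-(triethylsilyloxy)prosta-5,7,10,14-tetraen-1-oate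
Conditions: Pd(PPh3)4 (5 mol %), aq K3PO4, THF, rt, dark
Reagents that add atoms: none (both partners are the listed reactants)
Why: Suzuki–Miyaura coupling with retention at both alkenyl partners fixes 5E,7Z; the vinylogous acyl triflate should undergo oxidative addition to Pd(0)/PPh3 faster than the α-bromoenone C–Br at room temperature.

Step 12
Reactants: 15
Product: 16, Bromoclavulone III, methyl (5E,7Z,12R,14Z)-10-bromo-12-hydroxy-9-oxoprosta-5,7,10,14-tetraen-1-oate
Conditions: HF·pyridine, pyridine, THF, 0 °C, dark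
Reagents that add atoms: none
Why: Buffered fluoride desilylation of the tertiary TES ether; it is non-basic and only mildly acidic, so the cross-conjugated dienone, ester and vinyl bromide are untouched.

**Compound list**

1 | (Z)-oct-2-en-1-ol | CCCCC/C=C\CO | starting material
2 | (Z)-1-chlorooct-2-ene | CCCCC/C=C\CCl | intermediate
3 | (R)-4-(tert-butyldimethylsilyloxy)cyclopent-2-en-1-one | O=C1C=C[C@H](O[Si](C)(C)C(C)(C)C)C1 | starting material
4 | (1S,4R)-4-(tert-butyldimethylsilyloxy)-1-[(Z)-oct-2-en-1-yl]cyclopent-2-en-1-ol | O[C@]1(C/C=C\CCCCC)C=C[C@H](O[Si](C)(C)C(C)(C)C)C1 | intermediate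
5 | (1S,4R)-1-[(Z)-oct-2-en-1-yl]cyclopent-2-ene-1,4-diol | O[C@]1(C/C=C\CCCCC)C=C[C@H](O)C1 | intermediate
6 | (S)-4-hydroxy-4-[(Z)-oct-2-en-1-yl]cyclopent-2-en-1-one | O[C@]1(C/C=C\CCCCC)C=CC(=O)C1 | intermediate
7 | (S)-4-[(Z)-oct-2-en-1-yl]-4-(triethylsilyloxy)cyclopent-2-en-1-one | CC[Si](CC)(CC)O[C@]1(C/C=C\CCCCC)C=CC(=O)C1 | intermediate
8 | (4S)-4-[(Z)-oct-2-en-1-yl]-4-(triethylsilyloxy)-6-oxabicyclo[3.1.0]hexan-2-one (epoxide diastereomer mixture) | CC[Si](CC)(CC)O[C@]1(C/C=C\CCCCC)C2OC2C(=O)C1 | intermediate
9 | (S)-2-bromo-4-[(Z)-oct-2-en-1-yl]-4-(triethylsilyloxy)cyclopent-2-en-1-one | CC[Si](CC)(CC)O[C@]1(C/C=C\CCCCC)C=C(Br)C(=O)C1 | intermediate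
10 | (4R,5Z)-2-bromo-5-(hydroxymethylidene)-4-[(Z)-oct-2-en-1-yl]-4-(triethylsilyloxy)cyclopent-2-en-1-one | CC[Si](CC)(CC)O[C@]1(C/C=C\CCCCC)C=C(Br)C(=O)/C1=C\O | intermediate
11 | (Z)-[(5R)-3-bromo-5-[(Z)-oct-2-en-1-yl]-2-oxo-5-(triethylsilyloxy)cyclopent-3-en-1-ylidene]methyl triflate | CC[Si](CC)(CC)O[C@]1(C/C=C\CCCCC)C=C(Br)C(=O)/C1=C\OS(=O)(=O)C(F)(F)F | intermediate
12 | methyl hex-5-ynoate | C#CCCCC(=O)OC | starting material
13 | pinacolborane | CC1(C)OBOC1(C)C | starting material
14 | methyl (E)-6-(4,4,5,5-tetramethyl-1,3,2-dioxaborolan-2-yl)hex-5-enoate | COC(=O)CCC/C=C/B1OC(C)(C)C(C)(C)O1 | intermediate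
15 | methyl (5E,7Z,12R,14Z)-10-bromo-9-oxo-12-(triethylsilyloxy)prosta-5,7,10,14-tetraen-1-oate | CC[Si](CC)(CC)O[C@]1(C/C=C\CCCCC)C=C(Br)C(=O)/C1=C\C=C\CCCC(=O)OC | intermediate
16 | Bromoclavulone III | CCCCC/C=C\C[C@@]1(O)C=C(Br)C(=O)/C1=C\C=C\CCCC(=O)OC | target

**Totals**

Total steps: 12. Longest linear sequence: 11 (steps 1–9, 11, 12).

**Three steps most likely to fail, with fallbacks**

1. Step 9 (Z-selective, O-regioselective triflation; with step 8 it defines 7Z). If E-triflate or ring-O triflation dominates, change the bond formed. Convert 9 to the cyclic bis(2,2,2-trifluoroethyl) β-ketophosphonate (enol phosphate, then base-induced 1,3-phosphoryl shift) and run a Still–Gennari-type Z-selective Horner–Wadsworth–Emmons olefination with methyl (E)-7-oxohept-5-enoate.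
2. Step 11 (triflate versus C–Br chemoselectivity, and base sensitivity of the β-trifloxy enone). Remove the competition by postponing bromine: carry epoxy ketone 8 through formylation, triflation and Suzuki coupling, then unveil the α-bromoenone last by LiBr/AcOH opening and dehydration before desilylation.
3. Step 2 (α-selectivity, Z retention and facial selectivity of the allylbarium addition). Build the side chain without an allylic organometallic: Corey–Chaykovsky methylenation of 3 (anti to OTBS) to the spiro-epoxide, BF3-mediated opening at CH2 with lithium hept-1-ynylide, then Lindlar semi-hydrogenation to the Z-olefin.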